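Ring B is not coupled to ring A but grown on the ring A oxygen. The key step exploits the ring B pattern (C1' ester, C2' ether oxygen, C4' hydroxyl, C6' 3-oxopentyl chain, hydrogens at C3' and C5'). This pattern equals a cyclic 1,3-dioxygenated diene, a 4-benzyloxy-6-alkyl-2-pyranone (C3'–C6'), plus a polarised alkyne, a methyl propiolate whose beta carbon already carries the ring A aryloxy group (C1', C2'). One thermal operation forms C2'–C3' and C1'–C6', expels CO2 and leaves the complete arene. The crowded C3–O–C2' ether is thus made earlier, at an unhindered sp carbon. Ketal hydrolysis and a neutral hydrogenolysis finish the synthesis.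

Key step: step 12

Numbering used:
- Ring A: C1 carboxyl carbon, C2 pentyl, C3 ether oxygen, C4 methoxy, C5 H, C6 hydroxyl.
- Ring B: C1' ester carbon, C2' ether oxygen, C3' H, C4' hydroxyl, C5' H, C6' 3-oxopentyl.

Remark on the chemistry: the target has no stereocentre. The only stereocentres in the route are the two bridgeheads of the transient adduct 21 (racemic), and they vanish with CO2.

Design points:
- A free C3/C6 hydroquinone cannot be benzylated selectively at the chelated C6 hydroxyl. The Elbs sulfate is therefore kept on O3 while O6 is benzylated.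
- The ketal is removed before the benzyl groups, so the decarboxylation-prone 6-hydroxy acid never meets aqueous acid.
- The hydroxypyranone is O-benzylated under Mitsunobu conditions to avoid C3-benzylation.

Step 1
Reactants: 1 olivetol (5-pentylbenzene-1,3-diol)
Product: 2 olivetolic acid (2,4-dihydroxy-6-pentylbenzoic acid)
Conditions: MeOMgOCO2Me (2 M in DMF, excess), 120 °C, N2; then ice-cold 2 M HCl
Reagents that add atoms: methoxymagnesium methyl carbonate, CO[Mg]OC(=O)OC
Why: Kolbe–Schmitt-type ortho-carboxylation in which the magnesium phenoxide delivers CO2 to the carbon ortho to one hydroxyl and para to the other, as established for 5-alkylresorcinols, the labile acid staying chelated to magnesium until the cold quench.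

Step 2
Reactants: 2 olivetolic acid
Product: 3 benzyl 2,4-dihydroxy-6-pentylbenzoate
Conditions: BnBr (1.05 equiv), KHCO3, DMF, rt
Reagents that add atoms: benzyl bromide, BrCc1ccccc1
Why: Chemoselective SN2 O-alkylation of the carboxylate, since KHCO3 ionises only the acid and leaves both phenols protonated.

Step 3
Reactants: 3 benzyl 2,4-dihydroxy-6-pentylbenzoate
Product: 4 benzyl 2-hydroxy-4-methoxy-6-pentylbenzoate
Conditions: MeI (1.05 equiv), K2CO3 (1.1 equiv), acetone, rt to 40 °C
Reagents that add atoms: iodomethane, CI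
Why: Williamson etherification that distinguishes the phenols, because the 2-OH is held in a hydrogen bond to the ester carbonyl and the single equivalent of MeI is taken by the free 4-OH.

Step 4
Reactants: 4 benzyl 2-hydroxy-4-methoxy-6-pentylbenzoate
Product: 5 potassium 3-[(benzyloxy)carbonyl]-4-hydroxy-6-methoxy-2-pentylphenyl sulfate
Conditions: K2S2O8 (1.1 equiv), aq KOH, pyridine, 0 °C to rt; neutralise with CO2, wash out unchanged 4 with Et2O, extract the salt into n-BuOH
Reagents that add atoms: dipotassium peroxodisulfate, [K+].[K+].[O-]S(=O)(=O)OOS(=O)(=O)[O-]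
Why: Elbs persulfate oxidation, in which the phenolate attacks the peroxide oxygen through its para carbon (C5 of 4, which is C3 of ring A), so the regiochemistry is fixed, the new oxygen arrives masked as a sulfate monoester, and the doubly ortho-substituted ester next to a phenolate resists saponification.

Step 5
Reactants: 5 potassium 3-[(benzyloxy)carbonyl]-4-hydroxy-6-methoxy-2-pentylphenyl sulfate
Product: 7 benzyl 6-(benzyloxy)-3-hydroxy-4-methoxy-2-pentylbenzoate, via O-benzylated aryl sulfate salt 6 (not isolated)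
Conditions: BnBr, K2CO3, DMF, 50 °C; then 2 M HCl, THF, 50 °C
Reagents that add atoms: benzyl bromide, BrCc1ccccc1
Why: Williamson benzylation of the only free phenol while the non-nucleophilic sulfate blocks O3, followed by acid-catalysed S–O solvolysis of the aryl sulfate, the known way from an Elbs sulfate to a quinol monoether.

Step 6
Reactants: 7 benzyl 6-(benzyloxy)-3-hydroxy-4-methoxy-2-pentylbenzoate; 8 trichloroethylene
Product: 10 benzyl 6-(benzyloxy)-3-{[(E)-1,2-dichloroethenyl]oxy}-4-methoxy-2-pentylbenzoate, via dichloroacetylene 9 (not isolated)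
Conditions: 8 (1.5 equiv), K2CO3, DMF, 70 °C, Ar (9 is only generated in situ and never concentrated)
Reagents that add atoms: none
Why: Nucleophilic vinylation of a phenol with trichloroethylene, where base-induced loss of HCl gives the linear electrophile 9 and anti addition of the phenoxide sets the E geometry, so the two ortho groups of ring A hardly interfere.

Step 7
Reactants: 10 benzyl 6-(benzyloxy)-3-{[(E)-1,2-dichloroethenyl]oxy}-4-methoxy-2-pentylbenzoate
Product: 13 methyl 3-{4-(benzyloxy)-3-[(benzyloxy)carbonyl]-6-methoxy-2-pentylphenoxy}prop-2-ynoate, via chloroethynyl aryl ether 11 (not isolated), via lithium aryloxyacetylide 12 (not isolated)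
Conditions: n-BuLi (2.1 equiv, slow addition), THF, −78 °C; then ClCO2Me, −78 °C to 0 °C; pH 7 buffer work-up, Et3N-deactivated silica
Reagents that add atoms: methyl chloroformate, COC(=O)Cl
Why: Dichlorovinyl ether route to ynol ethers (vinyl deprotonation with beta-elimination of chloride, chlorine–lithium exchange, then C-acylation of the acetylide by a chloroformate), all of it fast at −78 °C, where the benzyl ester shielded by two ortho substituents should be attacked far more slowly.

Step 8
Reactants: 14 ethyl 4-oxohexanoate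
Product: 15 ethyl 3-(2-ethyl-1,3-dioxolan-2-yl)propanoate
Conditions: ethylene glycol (1.5 equiv), TsOH (cat.), toluene, Dean–Stark reflux
Reagents that add atoms: ethylene glycol, OCCO
Why: Acid-catalysed ketalisation driven by azeotropic removal of water, the ketone reacting in preference to the ester.

Step 9
Reactants: 16 methyl acetoacetate; 15 ethyl 3-(2-ethyl-1,3-dioxolan-2-yl)propanoate
Product: 18 methyl 7-(2-ethyl-1,3-dioxolan-2-yl)-3,5-dioxoheptanoate, via acetoacetate dianion 17 (not isolated)
Conditions: 16 (2.2 equiv), NaH then n-BuLi, THF, 0 °C; add 15 (1 equiv), 0 °C to rt; AcOH quench at 0 °C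
Reagents that add atoms: none
Why: Claisen-type acylation of a beta-keto ester dianion, which reacts only at its more basic terminal carbon, while the surplus dianion absorbs the acidic proton of the product and the ketal keeps the former ketone of 14 out of play.

Step 10
Reactants: 18 methyl 7-(2-ethyl-1,3-dioxolan-2-yl)-3,5-dioxoheptanoate
Product: 19 6-[2-(2-ethyl-1,3-dioxolan-2-yl)ethyl]-4-hydroxy-2H-pyran-2-one
Conditions: DBU (1.2 equiv), toluene, 90 °C; work-up with pH 4–5 phosphate buffer
Reagents that add atoms: none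
Why: Base-promoted enol lactonisation, in which the C5 enolate oxygen attacks the methyl ester in a 6-exo-trig acyl substitution and loss of methoxide gives the stabilised 4-hydroxy-2-pyranone under conditions that leave the ketal intact.

Step 11
Reactants: 19 6-[2-(2-ethyl-1,3-dioxolan-2-yl)ethyl]-4-hydroxy-2H-pyran-2-one
Product: 20 4-(benzyloxy)-6-[2-(2-ethyl-1,3-dioxolan-2-yl)ethyl]-2H-pyran-2-one
Conditions: BnOH, PPh3, DIAD, THF, 0 °C to rt
Reagents that add atoms: benzyl alcohol, OCc1ccccc1
Why: Mitsunobu etherification, for which the vinylogous acid (pKa near 5) is an ideal pronucleophile and which is known to alkylate 4-hydroxy-6-alkyl-2-pyranones at O4 without the C3-benzylation seen with benzyl halide and base.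

Step 12
Reactants: 13 methyl 3-{4-(benzyloxy)-3-[(benzyloxy)carbonyl]-6-methoxy-2-pentylphenoxy}prop-2-ynoate; 20 4-(benzyloxy)-6-[2-(2-ethyl-1,3-dioxolan-2-yl)ethyl]-2H-pyran-2-one
Product: 22 benzyl 6-(benzyloxy)-3-{5-(benzyloxy)-3-[2-(2-ethyl-1,3-dioxolan-2-yl)ethyl]-2-(methoxycarbonyl)phenoxy}-4-methoxy-2-pentylbenzoate, via bridged bicyclic lactone 21 (not isolated)
Conditions: 20 (2 equiv), BHT (cat.), dry 1,2-dichlorobenzene, base-washed sealed tube, Ar, 170 °C
Reagents that add atoms: none
Why: Proposed new method: a 3-aryloxypropiolate has not been used as the two-carbon partner of a 2-pyranone, but the closest known reaction type, the thermal Diels–Alder/retro-Diels–Alder benzannulation of 4-alkoxy-6-alkyl-2-pyranones with acetylenic esters, follows the same course. The pyranone diene C3=C4–C5=C6 adds across the alkyne, concertedly or in a strongly asynchronous Michael-like manner, to give the 2-oxabicyclo[2.2.2]octadienone 21, and a retro-[4+2] step then ejects the O1–C2 bridge as CO2, which makes the sequence irreversible. Ring B is closed by an intermolecular [4+2] cycloaddition, four carbons coming from 20 (C3' to C6') and two from 13 (C1' and C2'), and it is aromatic as soon as CO2 has left. The two bridgehead stereocentres of 21 form as a racemate, are tied to each other by the bicycle and are both erased on aromatisation, so no stereocontrol is needed. The selectivity required is regiochemical: the ring oxygen O1 and the 4-benzyloxy group both push electron density to pyranone C3, while the ester makes the aryloxy-bearing beta carbon of 13 the electrophilic end, so C3 should bond to C2' and C6 to C1', which places the ester between the ether oxygen and the side chain. Aryl ynol ethers lack the beta C–H needed for retro-ene collapse to a ketene, which is why 13 should bear the temperature, and the crowded ring A sits one oxygen away from the reacting carbon.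

Step 13
Reactants: 22 benzyl 6-(benzyloxy)-3-{5-(benzyloxy)-3-[2-(2-ethyl-1,3-dioxolan-2-yl)ethyl]-2-(methoxycarbonyl)phenoxy}-4-methoxy-2-pentylbenzoate
Product: 23 benzyl 6-(benzyloxy)-3-[5-(benzyloxy)-2-(methoxycarbonyl)-3-(3-oxopentyl)phenoxy]-4-methoxy-2-pentylbenzoate
Conditions: 1 M HCl (cat.), THF–H2O, rt
Reagents that add atoms: water, O
Why: Acid-catalysed ketal hydrolysis, run while the ring A acid is still a benzyl ester so that no electron-rich free o-hydroxybenzoic acid is exposed to acid and decarboxylation is excluded.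

Step 14
Reactants: 23 benzyl 6-(benzyloxy)-3-[5-(benzyloxy)-2-(methoxycarbonyl)-3-(3-oxopentyl)phenoxy]-4-methoxy-2-pentylbenzoate
Product: 24 epiphorellic acid 2 (6-hydroxy-3-[5-hydroxy-2-(methoxycarbonyl)-3-(3-oxopentyl)phenoxy]-4-methoxy-2-pentylbenzoic acid)
Conditions: H2 (1 atm), 10% Pd/C, EtOAc, rt; filter, evaporate below 30 °C
Reagents that add atoms: none
Why: Catalytic hydrogenolysis of the benzyl ester and both aryl benzyl ethers under neutral conditions, which leaves the dialkyl ketone, methyl ester and diaryl ether untouched and frees the sensitive acid only in the last operation.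

Compound list
1 | olivetol | CCCCCc1cc(O)cc(O)c1 | starting material
2 | olivetolic acid | CCCCCc1cc(O)cc(O)c1C(=O)O | intermediate
3 | benzyl 2,4-dihydroxy-6-pentylbenzoate | CCCCCc1cc(O)cc(O)c1C(=O)OCc1ccccc1 | intermediate
4 | benzyl 2-hydroxy-4-methoxy-6-pentylbenzoate | CCCCCc1cc(OC)cc(O)c1C(=O)OCc1ccccc1 | intermediate
5 | potassium 3-[(benzyloxy)carbonyl]-4-hydroxy-6-methoxy-2-pentylphenyl sulfate | CCCCCc1c(OS(=O)(=O)[O-])c(OC)cc(O)c1C(=O)OCc1ccccc1.[K+] | intermediate
6 | potassium 4-(benzyloxy)-3-[(benzyloxy)carbonyl]-6-methoxy-2-pentylphenyl sulfate (not isolated) | CCCCCc1c(OS(=O)(=O)[O-])c(OC)cc(OCc2ccccc2)c1C(=O)OCc1ccccc1.[K+] | intermediate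
7 | benzyl 6-(benzyloxy)-3-hydroxy-4-methoxy-2-pentylbenzoate | CCCCCc1c(O)c(OC)cc(OCc2ccccc2)c1C(=O)OCc1ccccc1 | intermediate
8 | trichloroethylene | ClC=C(Cl)Cl | starting material
9 | dichloroacetylene (not isolated) | ClC#CCl | intermediate
10 | benzyl 6-(benzyloxy)-3-{[(E)-1,2-dichloroethenyl]oxy}-4-methoxy-2-pentylbenzoate | CCCCCc1c(O/C(Cl)=C\Cl)c(OC)cc(OCc2ccccc2)c1C(=O)OCc1ccccc1 | intermediate
11 | benzyl 6-(benzyloxy)-3-[(chloroethynyl)oxy]-4-methoxy-2-pentylbenzoate (not isolated) | CCCCCc1c(OC#CCl)c(OC)cc(OCc2ccccc2)c1C(=O)OCc1ccccc1 | intermediate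
12 | benzyl 6-(benzyloxy)-3-[(lithioethynyl)oxy]-4-methoxy-2-pentylbenzoate (not isolated) | CCCCCc1c(OC#C[Li])c(OC)cc(OCc2ccccc2)c1C(=O)OCc1ccccc1 | intermediate
13 | methyl 3-{4-(benzyloxy)-3-[(benzyloxy)carbonyl]-6-methoxy-2-pentylphenoxy}prop-2-ynoate | COC(=O)C#COc1c(CCCCC)c(C(=O)OCc2ccccc2)c(OCc2ccccc2)cc1OC | intermediate
14 | ethyl 4-oxohexanoate | CCC(=O)CCC(=O)OCC | starting material
15 | ethyl 3-(2-ethyl-1,3-dioxolan-2-yl)propanoate | CCOC(=O)CCC1(CC)OCCO1 | intermediate
16 | methyl acetoacetate | CC(=O)CC(=O)OC | starting material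
17 | lithium sodium dianion of methyl acetoacetate (not isolated) | C=C([O-])C=C([O-])OC.[Li+].[Na+] | intermediate
18 | methyl 7-(2-ethyl-1,3-dioxolan-2-yl)-3,5-dioxoheptanoate | COC(=O)CC(=O)CC(=O)CCC1(CC)OCCO1 | intermediate
19 | 6-[2-(2-ethyl-1,3-dioxolan-2-yl)ethyl]-4-hydroxy-2H-pyran-2-one | O=C1C=C(O)C=C(CCC2(CC)OCCO2)O1 | intermediate
20 | 4-(benzyloxy)-6-[2-(2-ethyl-1,3-dioxolan-2-yl)ethyl]-2H-pyran-2-one | O=C1C=C(OCc2ccccc2)C=C(CCC2(CC)OCCO2)O1 | intermediate
21 | racemic methyl 5-(ring A aryloxy)-8-(benzyloxy)-1-[2-(2-ethyl-1,3-dioxolan-2-yl)ethyl]-3-oxo-2-oxabicyclo[2.2.2]octa-5,7-diene-6-carboxylate, one enantiomer drawn (not isolated) | O=C1O[C@@]2(CCC3(CC)OCCO3)C=C(OCc3ccccc3)[C@@H]1C(Oc1c(CCCCC)c(C(=O)OCc3ccccc3)c(OCc3ccccc3)cc1OC)=C2C(=O)OC | intermediate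
22 | benzyl 6-(benzyloxy)-3-{5-(benzyloxy)-3-[2-(2-ethyl-1,3-dioxolan-2-yl)ethyl]-2-(methoxycarbonyl)phenoxy}-4-methoxy-2-pentylbenzoate | CCCCCc1c(Oc2cc(OCc3ccccc3)cc(CCC3(CC)OCCO3)c2C(=O)OC)c(OC)cc(OCc2ccccc2)c1C(=O)OCc1ccccc1 | intermediate
23 | benzyl 6-(benzyloxy)-3-[5-(benzyloxy)-2-(methoxycarbonyl)-3-(3-oxopentyl)phenoxy]-4-methoxy-2-pentylbenzoate | CCCCCc1c(Oc2cc(OCc3ccccc3)cc(CCC(=O)CC)c2C(=O)OC)c(OC)cc(OCc2ccccc2)c1C(=O)OCc1ccccc1 | intermediate
24 | epiphorellic acid 2 | CCCCCc1c(Oc2cc(O)cc(CCC(=O)CC)c2C(=O)OC)c(OC)cc(O)c1C(=O)O | target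

Total step count: 14.
Longest linear sequence: 10 (steps 1–7, then 12–14). The pyranone branch (steps 8–11) is convergent.

Steps most likely to fail

1. Step 12 (the labelled step).
- Risk: the aryloxy donor raises the alkyne LUMO. The cycloaddition may therefore be slower than thermal degradation of the push-pull alkyne, by hydration from adventitious water or by oligomerisation. Erosion of regiocontrol is the lesser concern.
- Fallback, known chemistry only, sets out from 7 and rejoins at 23. Ring B is brought in ready-made and the ether is formed by copper catalysis.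
- Commercial 3,5-dibromophenol is benzylated (BnBr, K2CO3, DMF) to 1-(benzyloxy)-3,5-dibromobenzene F1. This is deprotonated between the two bromines (LDA, THF, −78 °C) and trapped with ClCO2Me to give methyl 4-(benzyloxy)-2,6-dibromobenzoate F2.
- Ullmann ether synthesis of 7 with an excess of the symmetrical dibromide (CuI, picolinic acid, K3PO4, DMSO, 90 °C) is assisted by the ortho ester. It should give benzyl 6-(benzyloxy)-3-[5-(benzyloxy)-3-bromo-2-(methoxycarbonyl)phenoxy]-4-methoxy-2-pentylbenzoate F3.
- Heck arylation of pent-1-en-3-ol (Pd(OAc)2, P(o-tol)3, Bu4NCl, NaHCO3, DMF, 100 °C), with migration of the double bond to the enol, installs the 3-oxopentyl chain and gives 23. Step 14 follows.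

2. Step 7.
- Risk: n-BuLi may add to the benzyl ester, metalate the benzylic CH2 or C5–H, or the ynol ether ester may hydrate during work-up.
- Fallback without organolithium sets out from 7 (bypassing steps 6 and 7) and rejoins at 13.
- The caesium phenoxide of 7 (Cs2CO3, DMF, rt) undergoes vinylic addition–elimination on methyl 3,3-dichloroacrylate. This gives methyl 3-{4-(benzyloxy)-3-[(benzyloxy)carbonyl]-6-methoxy-2-pentylphenoxy}-3-chloroprop-2-enoate F4 (E/Z mixture, both usable).
- The non-nucleophilic base LiHMDS (THF, −78 °C) then removes the alpha vinyl proton, and E1cB loss of chloride gives 13.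

3. Step 4.
- Risk: attack of the phenolate at its flanked para carbon may be sluggish. Over-oxidation of the electron-rich ring, poor solubility of the lipophilic phenolate, or partial saponification may also intervene.
- Fallback sets out from 4 (bypassing steps 4 and 5) and rejoins at 7.
- Bromination with NBS (MeCN, 0 °C) should go para to the free phenol, as halogenation of orsellinate-type esters does, giving benzyl 3-bromo-6-hydroxy-4-methoxy-2-pentylbenzoate F5.
- Benzylation (BnBr, K2CO3, DMF) gives benzyl 6-(benzyloxy)-3-bromo-4-methoxy-2-pentylbenzoate F6.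
- Miyaura borylation (B2pin2, Pd(OAc)2, SPhos, KOAc, dioxane, 90 °C) gives benzyl 6-(benzyloxy)-4-methoxy-2-pentyl-3-(4,4,5,5-tetramethyl-1,3,2-dioxaborolan-2-yl)benzoate F7.
- Oxidation (NaBO3·4H2O, THF–H2O, rt) gives 7.

Further compounds
F1 | step 12 | 1-(benzyloxy)-3,5-dibromobenzene | Brc1cc(Br)cc(OCc2ccccc2)c1
F2 | step 12 | methyl 4-(benzyloxy)-2,6-dibromobenzoate | COC(=O)c1c(Br)cc(OCc2ccccc2)cc1Br
F3 | step 12 | benzyl 6-(benzyloxy)-3-[5-(benzyloxy)-3-bromo-2-(methoxycarbonyl)phenoxy]-4-methoxy-2-pentylbenzoate | CCCCCc1c(Oc2cc(OCc3ccccc3)cc(Br)c2C(=O)OC)c(OC)cc(OCc2ccccc2)c1C(=O)OCc1ccccc1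
F4 | step 7 | methyl 3-{4-(benzyloxy)-3-[(benzyloxy)carbonyl]-6-methoxy-2-pentylphenoxy}-3-chloroprop-2-enoate (E/Z mixture) | COC(=O)C=C(Cl)Oc1c(CCCCC)c(C(=O)OCc2ccccc2)c(OCc2ccccc2)cc1OC
F5 | step 4 | benzyl 3-bromo-6-hydroxy-4-methoxy-2-pentylbenzoate | CCCCCc1c(Br)c(OC)cc(O)c1C(=O)OCc1ccccc1
F6 | step 4 | benzyl 6-(benzyloxy)-3-bromo-4-methoxy-2-pentylbenzoate | CCCCCc1c(Br)c(OC)cc(OCc2ccccc2)c1C(=O)OCc1ccccc1
F7 | step 4 | benzyl 6-(benzyloxy)-4-methoxy-2-pentyl-3-(4,4,5,5-tetramethyl-1,3,2-dioxaborolan-2-yl)benzoate | CCCCCc1c(B2OC(C)(C)C(C)(C)O2)c(OC)cc(OCc2ccccc2)c1C(=O)OCc1ccccc1
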